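**Strategy.** The five-membered ring is opened at O1–C2, between the phenol oxygen of ring A (the benzo ring) and the benzylic carbon that stands para to the 4-methoxy group of ring B. The precursor is a racemic, unprotected 1,2-diarylpropan-1-one, assembled in one step by phenol-directed hydroacylation. The key step exploits that C3 is stereolabile there (α to C=O, benzylic to ring A) and that C2 ionises easily once reduced. In one flask, hydrogenation with dynamic kinetic resolution fixes C3 as S, then acid turns C2–OH into a cation that O1 captures trans to the C3 methyl group. O1 thus serves first as directing group, then as nucleophile.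

Key step: step 4

Numbering: O1, C2, C3 and C3a to C7a as in 2,3-dihydrobenzofuran. Ring A is the benzo ring and ring B the aryl group on C2. The target is the trans (2S,3S) isomer.

Assumption: RuCl2[(R)-xylbinap][(R)-daipen] is taken to give the S carbinol, as with simple aryl ketones, and to reduce fastest the ketone enantiomer that leads to the like (Felkin-type) carbinol; if the other enantiomer reacts faster, the mirror-image catalyst is used, because only C3 is carried into the product.

Step 1
Reactants: 1 5-bromo-2-hydroxy-3-methoxybenzaldehyde; 2 (E)-prop-1-enylboronic acid pinacol ester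
Product: 3 2-hydroxy-3-methoxy-5-[(E)-prop-1-enyl]benzaldehyde
Conditions: Pd(dppf)Cl2 (3 mol %), K2CO3 (3 equiv), 1,4-dioxane/H2O, 80 °C
Reagents that add atoms: none
Why: Suzuki–Miyaura coupling at the only C–Br bond should transfer the alkenyl group with retention of its E geometry, and salicylaldehyde-type bromides are coupled under aqueous carbonate without protection of the phenol or the aldehyde.

Step 2
Reactants: 3 2-hydroxy-3-methoxy-5-[(E)-prop-1-enyl]benzaldehyde
Product: 4 2-ethenyl-6-methoxy-4-[(E)-prop-1-enyl]phenol
Conditions: MePPh3Br (2.5 equiv), KOtBu (2.5 equiv), THF, 0 °C to rt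
Reagents that add atoms: methyltriphenylphosphonium bromide, C[P+](c1ccccc1)(c1ccccc1)c1ccccc1.[Br-]
Why: Wittig methylenation with more than two equivalents of ylide, one of which is spent on the phenol proton, is the standard conversion of salicylaldehydes into 2-vinylphenols and leaves the propenyl group untouched.

Step 3
Reactants: 4 2-ethenyl-6-methoxy-4-[(E)-prop-1-enyl]phenol; 5 3-hydroxy-4,5-dimethoxybenzaldehyde
Product: 6 rac-1-(3-hydroxy-4,5-dimethoxyphenyl)-2-{2-hydroxy-3-methoxy-5-[(E)-prop-1-enyl]phenyl}propan-1-one
Conditions: [Rh(cod)(OMe)]2 (cat.), bis(dicyclohexylphosphino)methane (cat.), K3PO4 (cat.), THF, 70 °C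
Reagents that add atoms: none
Why: Phenoxide-directed intermolecular hydroacylation, established for 2-vinylphenols and non-chelating aryl aldehydes: the phenoxide of 4 holds monovalent rhodium next to the vinyl group, the small-bite-angle diphosphine keeps the acyl hydride from decarbonylation, and insertion through the five-membered O,C-rhodacycle gives the branched ketone, so that the C2–C3 bond forms with C3 deliberately racemic and the undirected internal propenyl group stays out of play.

Step 4
Reactants: 6 rac-1-(3-hydroxy-4,5-dimethoxyphenyl)-2-{2-hydroxy-3-methoxy-5-[(E)-prop-1-enyl]phenyl}propan-1-one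
Product: 8 (2S,3S)-2-(3-hydroxy-4,5-dimethoxyphenyl)-7-methoxy-3-methyl-5-[(E)-prop-1-enyl]-2,3-dihydrobenzofuran, via (1S,2S)-carbinol 7 (not isolated)
Conditions: RuCl2[(R)-xylbinap][(R)-daipen] (1 mol %), KOtBu (3 equiv), H2 (10 atm), degassed iPrOH, 25 °C; then HCl (4 M in dioxane, to pH 1), 0 °C to rt
Reagents that add atoms: none
Why: Under KOtBu ketone 6 racemises through its enolate faster than it is reduced, and the ruthenium dihydride formed from the precatalyst transfers hydride and proton in the outer sphere to the S ketone only, on the face that gives the 1S carbinol, so that 7 should form as the like (Felkin-type) isomer; this is the Noyori asymmetric hydrogenation with dynamic kinetic resolution, known for 1,2-diarylpropan-1-ones. Acid then protonates the C2 hydroxyl group, water leaves, and the benzylic cation, stabilised by the para 4-methoxy group of ring B, is captured by O1; this SN1-type cyclodehydration is the known closure of 2-(2-hydroxyaryl)-1-arylpropan-1-ols to 2-aryl-3-methyl-2,3-dihydrobenzofurans and of 2'-hydroxyisoflavan-4-ols to pterocarpans, the latter also in one pot after an asymmetric ketone reduction. The five-membered ring closes in the 5-exo-tet sense (5-exo-trig if the cation is drawn in its quinoid oxocarbenium form). C3 (S) is controlled by the catalyst through the resolution, whereas C2 (S) is controlled by C3, because ring B takes the face of the closing ring opposite to the methyl group and because reversible ionisation under acid drains any cis isomer into the more stable trans isomer, so the carbinol configuration of 7 is of no consequence. The step needs C=O over C=C selectivity, secured by the diphosphine/diamine catalyst that does not reduce the propenyl group, and site selectivity between the two phenols, secured because only O1 can reach C2 in a small ring. It also needs closure to outrun loss of H3 from the cation, which would erase C3, and protonation of the propenyl group; the intramolecular capture and a short exposure to acid at or below room temperature should secure both.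

**Compound list**
1 | 5-bromo-2-hydroxy-3-methoxybenzaldehyde | O=Cc1cc(Br)cc(OC)c1O | starting material
2 | (E)-prop-1-enylboronic acid pinacol ester | C/C=C/B1OC(C)(C)C(C)(C)O1 | starting material
3 | 2-hydroxy-3-methoxy-5-[(E)-prop-1-enyl]benzaldehyde | C/C=C/c1cc(OC)c(O)c(C=O)c1 | intermediate
4 | 2-ethenyl-6-methoxy-4-[(E)-prop-1-enyl]phenol | C/C=C/c1cc(OC)c(O)c(C=C)c1 | intermediate
5 | 3-hydroxy-4,5-dimethoxybenzaldehyde | O=Cc1cc(O)c(OC)c(OC)c1 | starting material
6 | rac-1-(3-hydroxy-4,5-dimethoxyphenyl)-2-{2-hydroxy-3-methoxy-5-[(E)-prop-1-enyl]phenyl}propan-1-one | C/C=C/c1cc(OC)c(O)c(c1)C(C)C(=O)c1cc(O)c(OC)c(OC)c1 | intermediate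
7 | (1S,2S)-1-(3-hydroxy-4,5-dimethoxyphenyl)-2-{2-hydroxy-3-methoxy-5-[(E)-prop-1-enyl]phenyl}propan-1-ol (not isolated) | C/C=C/c1cc(OC)c(O)c(c1)[C@H](C)[C@@H](c1cc(O)c(OC)c(OC)c1)O | intermediate
8 | (2S,3S)-2-(3-hydroxy-4,5-dimethoxyphenyl)-7-methoxy-3-methyl-5-[(E)-prop-1-enyl]-2,3-dihydrobenzofuran | C/C=C/c1cc(OC)c2c(c1)[C@H](C)[C@@H](c1cc(O)c(OC)c(OC)c1)O2 | target

Total step count: 4. Longest linear sequence: 4 steps (1 to 3 to 4 to 6 to 8). No protecting group is used.

**Steps most likely to fail**

Step 4. Three processes threaten this step.
- The two phenoxides may bind to ruthenium and slow the turnover.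
- Enolisation of the dianionic substrate may lag behind reduction, so that the resolution stops being dynamic and selectivity at C3 drops.
- Partial loss of H3 in the acid stage would erode C3 further.

The fallback sets out from 6 and comes back at 7. The dynamic resolution is replaced by a static kinetic resolution with separate racemisation, in a medium that keeps both phenols protonated. Noyori–Ikariya transfer hydrogenation with RuCl(p-cymene)[(S,S)-TsDPEN] in HCO2H/Et3N is run to about half conversion. Carbinol 7 is then separated by chromatography from the unreacted (R)-ketone F1. F1 is racemised back to 6 with DBU in toluene and recycled. Isolated 7 is closed to 8 with catalytic TsOH in CH2Cl2 at 0 °C.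

Step 3. Three processes threaten this step.
- The electron-rich aldehyde may decarbonylate.
- The ring B phenol may compete for rhodium.
- The vinylphenol may oligomerise at the reaction temperature.

The fallback sets out from 4 and 5 and comes back at 7. The C2–C3 bond is made by copper hydride catalysed reductive coupling of a vinylarene with a symmetrical aroyl anhydride. This needs no aldehyde C–H activation and sets C3 by enantioselective hydrocupration.
- Phenol 4 is silylated (TBSCl, imidazole, DMF) to the silyl ether of the vinylphenol F2.
- Aldehyde 5 is silylated in the same way to the silyloxy aldehyde F3.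
- F3 is oxidised (Pinnick oxidation, NaClO2, NaH2PO4, 2-methyl-2-butene) to the silyloxy acid F4.
- F4 is dehydrated (DCC, half an equivalent, CH2Cl2) to the symmetrical anhydride F5.
- Cu(OAc)2 with Ph-BPE (the ligand enantiomer that gives S at C3) and (MeO)2MeSiH in THF should hydrocuprate the terminal vinyl group of F2 in preference to the internal propenyl group. The benzylic copper species is acylated by F5, and the ketone is reduced in the same flask to the bis-silyl carbinol F6.
- TBAF in THF frees both phenols and gives 7, which is closed to 8 by the acid stage of step 4.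

Step 2. The ylide may add sluggishly to the phenoxide-deactivated aldehyde, and the electron-rich vinylphenol may oligomerise during work-up and concentration. The fallback sets out from 3 and comes back at 4, using a Peterson olefination. Me3SiCH2MgCl (2.2 equiv, THF, 0 °C) adds to 3 and gives the β-hydroxysilane F7. Catalytic TsOH in THF at 0 °C eliminates the silanol from F7 and gives 4. The solution of 4 can be carried into step 3 without concentration to dryness.

**Further compounds**
F1 | step 4 | (R)-1-(3-hydroxy-4,5-dimethoxyphenyl)-2-{2-hydroxy-3-methoxy-5-[(E)-prop-1-enyl]phenyl}propan-1-one | C/C=C/c1cc(OC)c(O)c(c1)[C@@H](C)C(=O)c1cc(O)c(OC)c(OC)c1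
F2 | step 3 | tert-butyl{2-ethenyl-6-methoxy-4-[(E)-prop-1-enyl]phenoxy}dimethylsilane | C/C=C/c1cc(OC)c(O[Si](C)(C)C(C)(C)C)c(C=C)c1
F3 | step 3 | 3-(tert-butyldimethylsilyloxy)-4,5-dimethoxybenzaldehyde | O=Cc1cc(O[Si](C)(C)C(C)(C)C)c(OC)c(OC)c1
F4 | step 3 | 3-(tert-butyldimethylsilyloxy)-4,5-dimethoxybenzoic acid | OC(=O)c1cc(O[Si](C)(C)C(C)(C)C)c(OC)c(OC)c1
F5 | step 3 | 3-(tert-butyldimethylsilyloxy)-4,5-dimethoxybenzoic anhydride | O=C(OC(=O)c1cc(O[Si](C)(C)C(C)(C)C)c(OC)c(OC)c1)c1cc(O[Si](C)(C)C(C)(C)C)c(OC)c(OC)c1
F6 | step 3 | (1S,2S)-1-[3-(tert-butyldimethylsilyloxy)-4,5-dimethoxyphenyl]-2-{2-(tert-butyldimethylsilyloxy)-3-methoxy-5-[(E)-prop-1-enyl]phenyl}propan-1-ol | C/C=C/c1cc(OC)c(O[Si](C)(C)C(C)(C)C)c(c1)[C@H](C)[C@@H](c1cc(O[Si](C)(C)C(C)(C)C)c(OC)c(OC)c1)O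
F7 | step 2 | rac-2-[1-hydroxy-2-(trimethylsilyl)ethyl]-6-methoxy-4-[(E)-prop-1-enyl]phenol | C/C=C/c1cc(OC)c(O)c(C(O)C[Si](C)(C)C)c1
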